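**Retrosynthetic overview**
1. Target ⇒ its penta-O-benzyl ether. One neutral hydrogenolysis at the end frees the four phenols and the carbinol.
2. Key disconnections are the two aryl ester C–O bonds on the para oxygens of the central ring, both made in one flask from a centrosymmetric tetra-O-benzyl terphenylquinone. The first comes from a carbene-catalysed redox O-acylation with 3-phenylpropanal, in which the quinone is both oxidant and acyl acceptor, so only one acyl can enter. The second comes from carbodiimide esterification of the single phenol thus unveiled.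
3. Terphenylquinone ⇒ double Suzuki–Miyaura coupling of 2,5-bis(benzyloxy)-3,6-dibromobenzoquinone with 4-(benzyloxy)phenylboronic acid. Dibromide ⇒ bromanil + NaOCH2Ph.
4. The only stereocentre is bought in ethyl (S)-3-hydroxybutanoate, which is O-benzylated and saponified. Its C–O and C–H bonds are never touched.
5. Ring order: no ring is built. The central ring is bromanil, the two outer rings come from the boronic acid, and the fourth ring comes from 3-phenylpropanal.

Assumption: stages run in one flask, or on an unpurified crude, count as one step.

Step 1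
Reactants: 1 tetrabromo-1,4-benzoquinone (bromanil); 2 sodium benzyloxide (sold as a 1.0 M solution in benzyl alcohol)
Product: 3 dibromoquinone (2,5-bis(benzyloxy)-3,6-dibromo-1,4-benzoquinone)
Conditions: NaOCH2Ph (1.0 M in BnOH, 2.05 equiv, dropwise), THF, −20 °C to 0 °C
Reagents that add atoms: sodium benzyloxide (2), [Na+].[O-]Cc1ccccc1
Why: Twofold addition–elimination (vinylogous nucleophilic acyl substitution) on the haloquinone; the first benzyloxy group acts as a vinylogous ester and deactivates the carbonyl it is conjugated to, so the second alkoxide enters at the distal position and gives the 2,5-pattern, as methoxide does.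

Step 2
Reactants: 3 dibromoquinone; 4 4-(benzyloxy)phenylboronic acid
Product: 5 terphenylquinone (2,5-bis(benzyloxy)-3,6-bis[4-(benzyloxy)phenyl]-1,4-benzoquinone)
Conditions: 4 (2.4 equiv), PdCl2(dppf) (5 mol%), K3PO4 (4 equiv), 1,4-dioxane (2% H2O), 80 °C, Ar; work-up in air
Reagents that add atoms: 4-(benzyloxy)phenylboronic acid (4), OB(O)c1ccc(OCc2ccccc2)cc1
Why: Double Suzuki–Miyaura coupling; the two equivalent C–Br bonds are vinylogous acyl bromides, so oxidative addition to zerovalent palladium is fast, and the weakly nucleophilic phosphate base spares the benzyloxy vinylogous esters.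

Step 3
Reactants: 6 ethyl (S)-3-hydroxybutanoate; 7 benzyl 2,2,2-trichloroacetimidate
Product: 9 (S)-3-(benzyloxy)butanoic acid, via ethyl ester 8 (not isolated)
Conditions: 7 (1.5 equiv), TfOH (5 mol%), CH2Cl2/cyclohexane 1:2, 0 °C to rt; filter, evaporate; then LiOH, THF/MeOH/H2O, rt; 1 M HCl, acid–base extraction
Reagents that add atoms: benzyl 2,2,2-trichloroacetimidate (7), N=C(OCc1ccccc1)C(Cl)(Cl)Cl; lithium hydroxide, [Li+].[OH-]
Why: Acid-catalysed imidate O-benzylation followed by ester saponification; neither stage breaks a bond at C3, so the purchased (S) centre is carried through unchanged.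

Step 4
Reactants: 5 terphenylquinone; 10 3-phenylpropanal; 9 (S)-3-(benzyloxy)butanoic acid
Product: 14 mixed diester (2,5-bis(benzyloxy)-3,6-bis[4-(benzyloxy)phenyl]-4-[(3-phenylpropanoyl)oxy]phenyl (S)-3-(benzyloxy)butanoate), via acyl azolium 11 (not isolated), via hydroquinone 12 (not isolated), via monoester 13 (not isolated)
Conditions: 10 (1.15 equiv, added over 2 h), 1,4-dimethyl-1,2,4-triazolium iodide (10 mol%), DBU (20 mol%), 4 Å MS, THF, Ar, rt to 40 °C until the quinone colour is gone; then 9 (1.3 equiv), DIC (1.4 equiv), DMAP (0.3 equiv), rt
Reagents that add atoms: 3-phenylpropanal (10), O=CCCc1ccccc1; (S)-3-(benzyloxy)butanoic acid (9), C[C@H](OCc1ccccc1)CC(=O)O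
Why: Proposed new method: redox-gated hetero-diacylation of a fully substituted quinone. The triazolylidene adds to 10 to give the electron-rich enaminol (Breslow-type adduct), which passes two electrons and a proton to quinone 5, whose reduction potential should lie near that of 1,4-naphthoquinone. This gives acyl azolium 11 paired with the mono-phenolate of 12, and collapse of the ion pair forms the first aryl ester C–O bond (13) and releases the carbene. An acyl azolium can arise only when a quinone is consumed, so acyl and arene are locked at 1:1. The two carbonyl oxygens of centrosymmetric 5 are equivalent, so one isomer results, and the absence of ring C–H bonds shuts off Stetter-type C-acylation. The single phenol unveiled para to the new ester is then closed by an ordinary Steglich esterification with 9, whose (S) centre is not touched. The closest known reaction types are the carbene-catalysed oxidative esterification of aldehydes with quinone oxidants and the carbene-catalysed mono-O-acylation of 1,4-naphthoquinones by aldehydes. Neither has been shown on 2,5-dialkoxy-3,6-diarylbenzoquinones or used to tell apart the two para oxygens of a terphenylquinone.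

Step 5
Reactants: 14 mixed diester
Product: 15 target (2,5-dihydroxy-3,6-bis(4-hydroxyphenyl)-4-[(3-phenylpropanoyl)oxy]phenyl (S)-3-hydroxybutanoate)
Conditions: H2 (1 atm), Pd(OH)2/C, THF/EtOAc 1:1, rt; filter under Ar, evaporate below 30 °C
Reagents that add atoms: none
Why: Heterogeneous catalytic hydrogenolysis (O-debenzylation) cleaves all five benzylic C–O bonds under neutral conditions, which leave both aryl esters, the phenyl ring and the (S) carbinol untouched and supply no base to trigger ortho acyl migration.

**Compound list**
1 | tetrabromo-1,4-benzoquinone (bromanil) | O=C1C(Br)=C(Br)C(=O)C(Br)=C1Br | starting material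
2 | sodium benzyloxide | [Na+].[O-]Cc1ccccc1 | starting material
3 | 2,5-bis(benzyloxy)-3,6-dibromo-1,4-benzoquinone | O=C1C(Br)=C(OCc2ccccc2)C(=O)C(Br)=C1OCc1ccccc1 | intermediate
4 | 4-(benzyloxy)phenylboronic acid | OB(O)c1ccc(OCc2ccccc2)cc1 | starting material
5 | 2,5-bis(benzyloxy)-3,6-bis[4-(benzyloxy)phenyl]-1,4-benzoquinone | O=C1C(OCc2ccccc2)=C(c2ccc(OCc3ccccc3)cc2)C(=O)C(OCc2ccccc2)=C1c1ccc(OCc2ccccc2)cc1 | intermediate
6 | ethyl (S)-3-hydroxybutanoate | C[C@H](O)CC(=O)OCC | starting material
7 | benzyl 2,2,2-trichloroacetimidate | N=C(OCc1ccccc1)C(Cl)(Cl)Cl | starting material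
8 | ethyl (S)-3-(benzyloxy)butanoate | C[C@H](OCc1ccccc1)CC(=O)OCC | intermediate
9 | (S)-3-(benzyloxy)butanoic acid | C[C@H](OCc1ccccc1)CC(=O)O | intermediate
10 | 3-phenylpropanal | O=CCCc1ccccc1 | starting material
11 | 1,4-dimethyl-5-(3-phenylpropanoyl)-1,2,4-triazol-4-ium (cation; counter-ion is the mono-phenolate of 12) | Cn1nc[n+](C)c1C(=O)CCc1ccccc1 | intermediate
12 | 2,5-bis(benzyloxy)-3,6-bis[4-(benzyloxy)phenyl]benzene-1,4-diol (present in step 4 as its mono-phenolate) | Oc1c(OCc2ccccc2)c(-c2ccc(OCc3ccccc3)cc2)c(O)c(OCc2ccccc2)c1-c1ccc(OCc2ccccc2)cc1 | intermediate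
13 | 2,5-bis(benzyloxy)-3,6-bis[4-(benzyloxy)phenyl]-4-hydroxyphenyl 3-phenylpropanoate | O=C(CCc1ccccc1)Oc1c(OCc2ccccc2)c(-c2ccc(OCc3ccccc3)cc2)c(O)c(OCc2ccccc2)c1-c1ccc(OCc2ccccc2)cc1 | intermediate
14 | 2,5-bis(benzyloxy)-3,6-bis[4-(benzyloxy)phenyl]-4-[(3-phenylpropanoyl)oxy]phenyl (S)-3-(benzyloxy)butanoate | C[C@H](OCc1ccccc1)CC(=O)Oc1c(OCc2ccccc2)c(-c2ccc(OCc3ccccc3)cc2)c(OC(=O)CCc2ccccc2)c(OCc2ccccc2)c1-c1ccc(OCc2ccccc2)cc1 | intermediate
15 | 2,5-dihydroxy-3,6-bis(4-hydroxyphenyl)-4-[(3-phenylpropanoyl)oxy]phenyl (S)-3-hydroxybutanoate (CNP0296884.1) | C[C@H](O)CC(=O)Oc1c(O)c(-c2ccc(O)cc2)c(OC(=O)CCc2ccccc2)c(O)c1-c1ccc(O)cc1 | target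

**Step count**
Total steps: 5. Longest linear sequence: 4 (steps 1, 2, 4, 5 from bromanil). Step 3 is a one-step side branch.

**Three steps most likely to fail**

Step 4 (the new method). There are four risks:
- Quinone 5 may be too weak an oxidant for the carbene–aldehyde adduct.
- The carbene may displace a vinylogous-ester benzyloxy group and be lost.
- Acyl azolium 11 that escapes the ion pair may acylate 13 instead of 12 and erode the 1:1 gating.
- DBU may drive aldol self-condensation of 10.

The fallback uses known chemistry and separates reduction from acylation. It sets out from 5, which is reduced with Na2S2O4 in THF/H2O under Ar to isolated hydroquinone 12. One equivalent of NaH in THF at 0 °C, then 3-phenylpropanoyl chloride (1.0 equiv) at −20 °C, gives a statistical mono-acylation. About half the material is obtained as 13 after chromatography, and recovered 12 is recycled. The fallback comes back to the route at 13, which is esterified with 9 under the DIC/DMAP conditions of step 4. New compounds: none F0.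

Step 2. Quinone 3 can oxidise zerovalent palladium or be reduced by the boronate (with homocoupling of 4), and the base can attack the vinylogous esters. The fallback moves the coupling to the arene oxidation level. It sets out from 3, which Na2S2O4 in THF/H2O reduces to 2,5-bis(benzyloxy)-3,6-dibromobenzene-1,4-diol F1. Double Suzuki–Miyaura coupling of this bromoarene with 4 (Pd(OAc)2/SPhos, K3PO4, dioxane/H2O, 90 °C, Ar) gives hydroquinone 12. Ag2O in CH2Cl2 at rt then re-oxidises it, and the fallback comes back to the route at 5.

Step 5. The two flanked central benzyl ethers and the secondary alkyl benzyl ether may cleave slowly. Long contact times invite ortho acyl migration and air oxidation of the product hydroquinone. The fallback replaces reductive surface chemistry with low-temperature Lewis-acid heterolysis and a cation trap. It sets out from 14, which is treated with BCl3 (10 equiv) and pentamethylbenzene (15 equiv) in CH2Cl2 at −78 °C and quenched cold with CHCl3/MeOH. Each benzyl group leaves as a cation captured by the arene, the esters are tolerated, the sec-alkyl C–O bond is not broken, and acyl migration is frozen at this temperature. It comes back to the route at 15. New compounds: none F0.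

**Further compounds**
F0 | step 4 | none | none
F1 | step 2 | 2,5-bis(benzyloxy)-3,6-dibromobenzene-1,4-diol | Oc1c(Br)c(OCc2ccccc2)c(O)c(Br)c1OCc1ccccc1
F0 | step 5 | none | none
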